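The runs come from a simulation on assumed constants.

The vessel is closed, stirred and of constant volume.

| flask | Sub | Rea | Spx | remark | time |
|---|---|---|---|---|---|
| elm | 0.10 M | 2.5 equiv | 5 mM | run made earlier |  |
| birch | 0.10 M | 4.3 equiv | 5 mM | run made earlier |  |
| alder | 0.10 M | 4.6 equiv | 5 mM | run made earlier |  |
| dusk | 0.10 M | 3.90 equiv | 5.00 mM |  | 10 min |
| dawn | 0.10 M | 5.10 equiv | 5.00 mM |  | 10 min |
| summer | 0.10 M | 3.00 equiv | 5.00 mM |  | 10 min |

- elm (time / min: Sub / %, Pdt / %): 0.833: 92.8, 7.4; 2.50: 81.5, 21.1; 5.00: 65.9, 32.3; 8.00: 54.8, 43.2
- birch (time / min: Sub / %, Pdt / %): 0.833: 85.7, 10.5; 2.50: 70.0, 30.7; 5.00: 48.1, 51.1; 8.00: 34.4, 64.4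
- alder (time / min: Sub / %, Pdt / %): 2.00: 72.8, 29.0; 4.00: 53.0, 47.0; 5.00: 48.1, 53.0; 8.00: 32.0, 68.7

(scatter of a reading: 1 percentage point)

* part of the Sub that has reacted at the end, dusk
* part of the Sub that has reacted at the end, dawn
* part of the Sub that has reacted at the end, summer
* what raising the equivalents of Rea from its lowest to its highest value here does to the part of the Sub that has reacted (changes below 5 percentage points count as none) (it rises / it falls / no change)

- what was read earlier has a scatter of 1 percentage point, one standard deviation

In birch at 8.00 min, Sub and Pdt together make 98.8% of the charge, and the new flasks hold 3.00 equiv of Rea or more. I take the end state to be Sub turned into Pdt, and what I need is how far it gets by 10 min.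

I take the fraction of Sub left as exp(−κ·e·t), with e the equivalents of Rea and t the time. This holds Rea at its charge, a pseudo-first-order view. In this rule κ, e and t weigh alike: a small relative error in any of them moves the part reacted by that error times the exponent times the fraction left. The recipe sets e and t, so they cost nothing. Spx is charged at 5.00% of the Sub; if each Spx took one Rea, summer would lose 1.67% of its Rea, hardly any, so Spx needn't be known well. Sub stands at 0.10 M in old and new flasks, so it stays inside κ. That leaves κ as the number to know well.

Birch's last reading gives κ = 0.0310 min⁻¹, the first-order constant per equivalent of Rea. Elm gives 0.0301 min⁻¹ and alder 0.0310 min⁻¹, so the last readings of these runs scale with Rea. My reckoning is 60.6% reacted for summer, 70.2% for dusk and 79.4% for dawn, a rise of 19 percentage points from summer to dawn, beyond the margin of 5 points. Rea does get used, so I read these as slightly high.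

The forecast, reckoned “allowing for Rea consumption”, says 59.3% for summer, 69.3% for dusk and 79% for dawn, each less than mine , and for the trend, it rises.

The flask gives 57.8% for summer, 68.3% for dusk and 78.7% for dawn, so from summer to dawn it rises, by 21 points. In dusk at 10.0 min, free Rea stands at 63.7% of its charge, not at the full charge my rule holds.

    Rea + Spx → Rea.Spx (k = 0.340 L mol⁻¹ s⁻¹)
    Rea + Bpr ⇌ Rea.Bpr, settled at all times (K = 1300 L mol⁻¹)
    Sub + Rea → Bpr + Pdt (k = 0.00640 L mol⁻¹ s⁻¹)

For a neighbour like summer but with 12.0 equiv of Rea, the rule leaves 2.42% of the Sub, and that flask holds 1.8% at 10.0 min.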